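The numbers in the tables come from a simulation from invented constants, noise included.

Per molar of substrate charged, your two earlier runs read alike, so that is the unit I reckoned in. You guessed that the long time in eta would beat the strong charge in zeta.

| flask | substrate | free catalyst | remark | time |
|---|---|---|---|---|
| oak | 0.66 M | 9.2 mol% | run made earlier |  |
| cedar | 1.2 M | 9.2 mol% | run made earlier |  |
| eta | 1.2 M | 9.2 mol% |  | 30 h |
| zeta | 2.0 M | 9.2 mol% |  | 8.0 h |

- oak (time / h: product / %, substrate / %): 0.250: 1.7, 98.0; 0.833: 4.3, 95.0; 1.33: 7.5, 92.3; 2.00: 7.8, 90.1; 3.00: 12.3, 89.1; 4.00: 12.0, 89.5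
- cedar (time / h: product / %, substrate / %): 0.667: 8.1, 93.0; 1.33: 12.2, 86.9; 2.00: 16.4, 84.9; 2.50: 17.2, 82.4; 3.00: 18.2, 80.8; 4.00: 22.3, 79.7

(each reading ± 1 percentage point)

- steps that have been proposed: catalyst intermediate -> free catalyst + product; substrate + free catalyst <-> catalyst intermediate; free catalyst <-> dormant form
- where the amount of substrate changes, what is given in equivalents or mol% on it follows

* the winner by amount of product, in percent of the substrate charged; "neither" if no more than 2 percentage points parts them (eta / zeta / neither)
* how much product is there at the end, in percent of the substrate charged: eta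
* how much product is there at the end, in percent of the substrate charged: zeta

The loading is 9.2 mol% in oak, cedar, eta and zeta, so the catalyst charged rose in step with the starting c(substrate). I therefore froze that proportion and used D, the natural logarithm of charged over remaining substrate, divided by the starting c(substrate). At 4.00 h, oak gave 0.168 M⁻¹ and cedar 0.189 M⁻¹, and I took their mean, 0.179 M⁻¹.

Beyond that time I assumed a straight, pseudo-first-order tail with free catalyst constant. The pooled rise from 2.00 h gave 2.62 × 10⁻⁴ M⁻¹ min⁻¹, which may still hold some of the early fall. The rise from 3.00 h gave 3.86 × 10⁻⁵ M⁻¹ min⁻¹, which lies deep in the scatter. I took the midpoint, 1.50 × 10⁻⁴ M⁻¹ min⁻¹, as the tail slope, the gain in D per minute.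

Counting lost substrate as product, I committed to 39.1% for eta and 34.9% for zeta, so eta came out ahead. That order was weak: the lower slope gave eta 24.9% and zeta 31.3%, which puts zeta ahead.

The forecast named eta, with 48% for eta and 39% for zeta, its ground being that “the slow tail has longer to run”, and its eta stood above mine.

The simulation gave 37.1% for eta and 36.8% for zeta, so with a margin of 2 percentage points the answer is neither.

    catalyst intermediate → free catalyst + product (k = 3.50 min⁻¹)
    substrate + free catalyst ⇌ catalyst intermediate (K = 0.210 M⁻¹, k = 0.0240 M⁻¹ min⁻¹)
    free catalyst ⇌ dormant form (K = 17.0, k = 0.0110 min⁻¹)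

My slope proved high. Eta climbed 1.19 × 10⁻⁴ M⁻¹ min⁻¹ over its second half, and zeta, read again at 15 h, climbed 1.20 × 10⁻⁴ M⁻¹ min⁻¹ after 8.0 h, both less than my figure. In zeta at 1.13 h, the forward half-life of free catalyst going to the dormant form was 1.1 h, shorter than the 5.4 h forward half-life of substrate in its binding step. By 8.00 h, zeta held 94.0% of its catalyst charged as dormant form and 5.92% as free catalyst.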